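**Strategy.** The route rests on cutting the dimethylpyran ring off ring B at both the C3'–CH= bond and the O4'–C(CH3)2 bond. This leads back to prenal and the unprotected (2S)-6,8-diprenyl-7,4'-dihydroxyflavanone. One phenylboronic-acid-templated annulation (ortho-hydroxyalkylation, o-quinone methide formation, oxa-6π electrocyclisation) adds all five carbons and closes the last ring without protecting groups. It exploits that the ring A phenol O7 is flanked by the prenylated carbons C6 and C8 and is deactivated by C4=O, whereas the ring B phenol O4' has two equivalent free ortho carbons, C3'/C5'. C2 is set earlier by rhodium-catalysed asymmetric 1,4-addition of an arylboronic acid to a 6,8-diprenylchromone.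

Key step: step 6

Remark: flavonoid numbering is used (O1, C2, C3, C4, C4a, C5–C8, C8a; ring B C1'–C6'), the stereocentre of the target is C2 and is (S), and the (S)-biaryl diphosphine of step 4 is assumed to give (2S) by analogy with the (S)-BINAP/cycloalkenone model (the (R)-ligand is taken if the sense proves opposite).

Step 1
Reactants: 1 7-hydroxy-4H-chromen-4-one (7-hydroxychromone)
Product: 2 7-hydroxy-6,8-diiodo-4H-chromen-4-one
Conditions: I2 (0.85 equiv), HIO3 (0.42 equiv), EtOH/H2O, 40 °C
Reagents that add atoms: iodine, II; iodic acid, O=I(=O)O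
Why: Electrophilic aromatic iodination with I2/HIO3, in which the 7-OH activates exactly its two ortho carbons C6 and C8, whereas C5 is unactivated and the pyrone carbon C3 is a far poorer nucleophile.

Step 2
Reactants: 2 7-hydroxy-6,8-diiodo-4H-chromen-4-one
Product: 3 6,8-diiodo-7-(methoxymethoxy)-4H-chromen-4-one
Conditions: MOMCl, K2CO3, acetone, 0 °C to rt
Reagents that add atoms: chloromethyl methyl ether (MOMCl), COCCl
Why: Williamson-type O-alkylation of the acidic, doubly ortho-iodinated phenol with the small electrophile MOMCl masks the proton that would protonate the allylstannane in step 3 and deactivate the chromone in step 4, and anhydrous K2CO3 leaves the pyrone ring intact.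

Step 3
Reactants: 3 6,8-diiodo-7-(methoxymethoxy)-4H-chromen-4-one; 4 tributyl(3-methylbut-2-en-1-yl)stannane (2.5 equiv)
Product: 5 7-(methoxymethoxy)-6,8-bis(3-methylbut-2-en-1-yl)-4H-chromen-4-one
Conditions: Pd(PPh3)4 (10 mol %), DMF, 90 °C
Reagents that add atoms: none
Why: Twofold Stille coupling of the two aryl iodides under neutral conditions that spare the base-sensitive pyrone, with C–C reductive elimination at the unsubstituted allyl terminus expected to give the linear 3-methylbut-2-enyl groups.

Step 4
Reactants: 5 7-(methoxymethoxy)-6,8-bis(3-methylbut-2-en-1-yl)-4H-chromen-4-one; 6 [4-(methoxymethoxy)phenyl]boronic acid (2 equiv)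
Product: 7 (2S)-7-(methoxymethoxy)-2-[4-(methoxymethoxy)phenyl]-6,8-bis(3-methylbut-2-en-1-yl)-2,3-dihydro-4H-chromen-4-one
Conditions: [RhCl(C2H4)2]2 (1.5 mol %), (S)-6,6'-dimethoxy-2,2'-bis[bis(3,4,5-trifluorophenyl)phosphino]-1,1'-biphenyl (3.3 mol %), KOH (10 mol %), toluene/H2O, 25 °C
Reagents that add atoms: none
Why: Hayashi–Miyaura rhodium-catalysed asymmetric 1,4-addition, a reaction type known for chromones, in which the aryl–rhodium species held by the electron-poor (S)-diphosphine inserts C2=C3 from one face and so sets C2 as (S), while room temperature and only catalytic base suppress 1,2-addition and retro-oxa-Michael racemisation and the trisubstituted prenyl alkenes do not compete for rhodium.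

Step 5
Reactants: 7 (2S)-7-(methoxymethoxy)-2-[4-(methoxymethoxy)phenyl]-6,8-bis(3-methylbut-2-en-1-yl)-2,3-dihydro-4H-chromen-4-one
Product: 8 (2S)-7-hydroxy-2-(4-hydroxyphenyl)-6,8-bis(3-methylbut-2-en-1-yl)-2,3-dihydro-4H-chromen-4-one
Conditions: conc. HCl (cat.), MeOH/THF, 40 °C
Reagents that add atoms: none
Why: Acid-catalysed acetal exchange with methanol (MOM cleavage) frees both phenols at once under conditions mild enough to leave the prenyl groups uncyclised and, being free of base, not to open ring C, so that C2 stays (S).

Step 6
Reactants: 8 (2S)-7-hydroxy-2-(4-hydroxyphenyl)-6,8-bis(3-methylbut-2-en-1-yl)-2,3-dihydro-4H-chromen-4-one; 9 3-methylbut-2-enal (prenal, 3 equiv)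
Product: 12 (2S)-2-(2,2-dimethyl-2H-chromen-6-yl)-7-hydroxy-6,8-bis(3-methylbut-2-en-1-yl)-2,3-dihydro-4H-chromen-4-one, via benzodioxaborin 10 (not isolated), via ortho-quinone methide 11 (not isolated)
Conditions: PhB(OH)2 (1.5 equiv), AcOH, toluene, reflux, Dean–Stark
Reagents that add atoms: none
Why: The ring B phenol O4'–H and PhB(OH)2 condense to an aryl boronate that binds prenal and delivers its carbonyl carbon through a closed six-membered transition state to the ortho carbon C3', giving benzodioxaborin 10, which on further heating undergoes cycloreversion with loss of PhB=O to the ortho-quinone methide 11. The closest known reaction type is the phenylboronic-acid-mediated annulation of phenols with α,β-unsaturated aldehydes to 2H-chromenes (a formal [3+3] condensation/oxa-6π sequence). The dimethylpyran ring closes by a thermally allowed disrotatory oxa-6π electrocyclisation of the 1-oxatriene O4'=C4'–C3'=CH–CH=C(CH3)2, which forms the hindered O–C(CH3)2 bond and is driven by rearomatisation of ring B. No stereocentre is created in 12 (the boracycle carbon of 10 forms as a mixture of epimers and becomes sp2 again in 11, so both converge), and C2 should stay (S) because the medium is weakly acidic and free of base, which disfavours retro-oxa-Michael opening of ring C. The step needs chemoselectivity between two free phenols and regioselectivity on ring B: O7 can only form a reversible, unproductive boronate because C6 and C8 both carry prenyl groups and ring A is deactivated by C4=O, C3' and C5' are equivalent so that one regioisomer results, and ring B has no phenol left after closure so that a second annulation is excluded. The absence of amine and of strong acid keeps the C3 methylene from aldol condensation with prenal and the o-prenylphenol units of ring A from chroman formation.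

**Compound list**
1 | 7-hydroxy-4H-chromen-4-one | O=c1ccoc2cc(O)ccc12 | starting material
2 | 7-hydroxy-6,8-diiodo-4H-chromen-4-one | O=c1ccoc2c(I)c(O)c(I)cc12 | intermediate
3 | 6,8-diiodo-7-(methoxymethoxy)-4H-chromen-4-one | COCOc1c(I)cc2c(=O)ccoc2c1I | intermediate
4 | tributyl(3-methylbut-2-en-1-yl)stannane | CCCC[Sn](CCCC)(CCCC)CC=C(C)C | starting material
5 | 7-(methoxymethoxy)-6,8-bis(3-methylbut-2-en-1-yl)-4H-chromen-4-one | COCOc1c(CC=C(C)C)cc2c(=O)ccoc2c1CC=C(C)C | intermediate
6 | [4-(methoxymethoxy)phenyl]boronic acid | COCOc1ccc(cc1)B(O)O | starting material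
7 | (2S)-7-(methoxymethoxy)-2-[4-(methoxymethoxy)phenyl]-6,8-bis(3-methylbut-2-en-1-yl)-2,3-dihydro-4H-chromen-4-one | CC(C)=CCc1cc2c(c(CC=C(C)C)c1OCOC)O[C@H](c1ccc(OCOC)cc1)CC2=O | intermediate
8 | (2S)-7-hydroxy-2-(4-hydroxyphenyl)-6,8-bis(3-methylbut-2-en-1-yl)-2,3-dihydro-4H-chromen-4-one | CC(C)=CCc1cc2c(c(CC=C(C)C)c1O)O[C@H](c1ccc(O)cc1)CC2=O | intermediate
9 | 3-methylbut-2-enal (prenal) | CC(C)=CC=O | starting material
10 | (2S)-7-hydroxy-6,8-bis(3-methylbut-2-en-1-yl)-2-[4-(2-methylprop-1-en-1-yl)-2-phenyl-4H-1,3,2-benzodioxaborinin-6-yl]-2,3-dihydro-4H-chromen-4-one, both epimers at the boracycle carbon C4 | CC(C)=CCc1cc2c(c(CC=C(C)C)c1O)O[C@H](c1ccc3OB(c4ccccc4)OC(C=C(C)C)c3c1)CC2=O | intermediate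
11 | (2S)-7-hydroxy-6,8-bis(3-methylbut-2-en-1-yl)-2-[(3Z)-3-(3-methylbut-2-en-1-ylidene)-4-oxocyclohexa-1,5-dien-1-yl]-2,3-dihydro-4H-chromen-4-one | CC(C)=CCc1cc2c(c(CC=C(C)C)c1O)O[C@H](C1=C/C(=C/C=C(C)C)C(=O)C=C1)CC2=O | intermediate
12 | (2S)-2-(2,2-dimethyl-2H-chromen-6-yl)-7-hydroxy-6,8-bis(3-methylbut-2-en-1-yl)-2,3-dihydro-4H-chromen-4-one | CC(C)=CCc1cc2c(c(CC=C(C)C)c1O)O[C@H](c1ccc3c(c1)C=CC(C)(C)O3)CC2=O | target

Total step count: 6. Longest linear sequence: 6 steps (1 → 2 → 3 → 5 → 7 → 8 → 12).

**Steps most likely to fail**

First, step 6.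
- **What may go wrong:** The templated C–C bond formation may be slow at a phenol ring that carries no second donor group. Prenal may be consumed by self-condensation. Prolonged heating may erode the configuration at C2 through reversible opening of ring C.
- **Fallback:** It sets out from 8 and comes back at 12. It splits the annulation into a C–C bond formation and an oxidative ring closure at lower temperature. Friedel–Crafts ortho-prenylation with 2-methylbut-3-en-2-ol and BF3·OEt2 in dioxane at room temperature can only strike C3'/C5', because ring A has no free activated position. It should give (2S)-7-hydroxy-2-[4-hydroxy-3-(3-methylbut-2-en-1-yl)phenyl]-6,8-bis(3-methylbut-2-en-1-yl)-2,3-dihydro-4H-chromen-4-one F1. Dehydrogenative cyclisation with DDQ (1 equiv, benzene, rt to 60 °C) should then abstract hydride from the benzylic methylene of the more electron-rich ring B prenylphenol. This generates the same ortho-quinone methide 11, which closes to 12.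

Second, step 4.
- **What may go wrong:** Insertion of the electron-rich, 8-substituted chromone into the aryl–rhodium bond may be sluggish, so that protodeboronation outruns it. Facial discrimination may also be insufficient.
- **Fallback:** It sets out from 5 (with 6) and comes back at 7. It replaces asymmetric C–C bond formation by resolution. A non-asymmetric conjugate addition with Pd(OCOCF3)2/2,2'-bipyridine in aqueous medium should give racemic 7-(methoxymethoxy)-2-[4-(methoxymethoxy)phenyl]-6,8-bis(3-methylbut-2-en-1-yl)-2,3-dihydro-4H-chromen-4-one F2. Kinetic resolution follows by Noyori asymmetric transfer hydrogenation (RuCl[(R,R)-TsDPEN](p-cymene), HCO2H/Et3N, rt, stopped shortly after half conversion). It should reduce the matched (2R)-ketone to the cis alcohol (2R,4R)-7-(methoxymethoxy)-2-[4-(methoxymethoxy)phenyl]-6,8-bis(3-methylbut-2-en-1-yl)-3,4-dihydro-2H-chromen-4-ol F3. The (2S)-ketone 7 is left untouched and is separated by chromatography.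

Third, step 3.
- **What may go wrong:** Allyl transposition may occur during coupling, with bond formation through the substituted terminus. The reaction may stall after the first coupling next to the ortho substituents. Iodine may be lost reductively.
- **Fallback:** It sets out from 3 and comes back at 5. It removes the regiochemical question. Twofold Stille allylation with allyltributylstannane (Pd(PPh3)4, DMF, 90 °C), whose two allyl termini are equivalent, should give 7-(methoxymethoxy)-6,8-bis(prop-2-en-1-yl)-4H-chromen-4-one F4. Twofold olefin cross metathesis with excess 2-methylbut-2-ene (Grubbs second-generation catalyst, CH2Cl2, 40 °C) should convert both allyl groups into prenyl groups. The push–pull C2=C3 bond of the pyrone should stay inert.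

**Further compounds**
F1 | step 6 | (2S)-7-hydroxy-2-[4-hydroxy-3-(3-methylbut-2-en-1-yl)phenyl]-6,8-bis(3-methylbut-2-en-1-yl)-2,3-dihydro-4H-chromen-4-one | CC(C)=CCc1cc2c(c(CC=C(C)C)c1O)O[C@H](c1ccc(O)c(CC=C(C)C)c1)CC2=O
F2 | step 4 | racemic 7-(methoxymethoxy)-2-[4-(methoxymethoxy)phenyl]-6,8-bis(3-methylbut-2-en-1-yl)-2,3-dihydro-4H-chromen-4-one | CC(C)=CCc1cc2c(c(CC=C(C)C)c1OCOC)OC(c1ccc(OCOC)cc1)CC2=O
F3 | step 4 | (2R,4R)-7-(methoxymethoxy)-2-[4-(methoxymethoxy)phenyl]-6,8-bis(3-methylbut-2-en-1-yl)-3,4-dihydro-2H-chromen-4-ol | CC(C)=CCc1cc2c(c(CC=C(C)C)c1OCOC)O[C@@H](c1ccc(OCOC)cc1)C[C@H]2O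
F4 | step 3 | 7-(methoxymethoxy)-6,8-bis(prop-2-en-1-yl)-4H-chromen-4-one | COCOc1c(CC=C)cc2c(=O)ccoc2c1CC=C
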